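Wednesday's flask, charged with 0.64 equiv of incoming ligand, has its highest reading of complex with one exchanged at 1.33 min, namely 39.9%. Thursday's flask, with 1.4 equiv, reads 71.2% at that same time.

the same everywhere: starting complex 0.10 M
- Wednesday's: incoming ligand 0.64 equiv; leaving ligand 1 equiv; run made earlier
- Thursday's: incoming ligand 1.4 equiv; leaving ligand 1 equiv; run made earlier
- flask: incoming ligand 0.950 equiv; leaving ligand 1.00 equiv; time 10 min

| run | time / min | complex with one exchanged / % | starting complex / % |
|---|---|---|---|
| Wednesday's | 0.200 | 29.5 | 68.0 |
| Wednesday's | 0.500 | 39.7 | 59.3 |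
| Wednesday's | 1.33 | 39.9 | 59.5 |
| Wednesday's | 3.00 | 36.5 | 62.9 |
| Wednesday's | 8.00 | 28.9 | 68.1 |
| Thursday's | 0.200 | 51.7 | 42.1 |
| Thursday's | 0.500 | 68.6 | 28.7 |
| Thursday's | 1.33 | 71.2 | 28.0 |
| Thursday's | 3.00 | 61.5 | 37.9 |
| Thursday's | 8.00 | 43.8 | 53.6 |

(each reading ± 0.5 percentage points)

- time up to 10 min at which complex with one exchanged stands highest
- the amount of complex with one exchanged, in percent of the starting complex charged, at that time



I call that highest reading, taken per equivalent of incoming ligand charged, the capture share s. As readings, s is 62.3% on Wednesday and 50.9% on Thursday, so it is smaller at the larger charge. The new flask holds 0.950 equiv, between the two, and I assume s falls steadily between them. Wednesday's share then gives a bound from above, 59.2%, and Thursday's a bound from below, 48.3%. A straight line between the two shares tightens this to s = 57.7%, so I expect a top of 54.8%. For the time, Wednesday's readings at 0.500 min and 1.33 min are 39.7% and 39.9%, with a scatter of 0.5 percentage points, and by 3.00 min the reading has dropped to 36.5%. So for the new flask I expect the top between 0.500 min and 1.33 min, and that is where I watch. The forecast gives 55% near 0.9 min, “interpolating with curvature”, which stands inside my bracket.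

The flask tops at 55.9% at 0.871 min, inside the bracket, which makes its share 58.8% against my 57.7%. At that moment decomposed reagent stands at 0.0349 M, or 36.7% of the incoming ligand charged.

    incoming ligand → decomposed reagent (k = 0.0366 /s)
    complex with one exchanged + incoming ligand ⇌ leaving ligand + complex with two exchanged (K = 0.430, k = 1.88 /M/s)
    starting complex + incoming ligand ⇌ leaving ligand + complex with one exchanged (K = 57.2, k = 1.02 /M/s)
    2 starting complex → homo dimer (k = 7.24 × 10⁻⁴ /M/s)
    complex with two exchanged + incoming ligand ⇌ leaving ligand + complex with three exchanged (K = 0.751, k = 7.59 /M/s)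

Extending my line to the same flask with 0.570 equiv gives s = 63.4%, and so a top of 36.1%. The computed flask reaches 36.8%.

All runs are simulated for an exercise, and the scatter is random.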